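**Retrosynthetic overview**
1. Target 16 ⇐ 3-substituted 4-hydroxycoumarin 13 by alkaline ring opening and loss of C2 as CO2; the bought pyranone ring serves as a masked 2-hydroxyaryl methyl ketone.
2. 13 ⇐ 4-allyloxycoumarin 12 by an enantioselective O→C [3,3] shift that turns the C4–O–allyl link into the quaternary centre; 12 ⇐ coumarin 11 + allylic alcohol 8 by C–O bond formation (Mitsunobu), the main disconnection.
3. 8 ⇐ alkyne diol 7: the furan is closed by C–O bond formation (5-endo hydroalkoxylation, then dehydration). It is the only ring built, and it is made before the union with the coumarin.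
4. 7 ⇐ allylic bromide 3 + alkyne diol 5 (sp–sp3 coupling); 3 from geranyl acetate (allylic oxidation, bromination); 5 from hydroxyacetone.

Assumption: the sense of induction of the catalyst in step 8 can be established on the first run; either enantiomer is made from the corresponding diamine.

**Route**

Step 1
Reactants: 1 geranyl acetate [(2E)-3,7-dimethylocta-2,6-dien-1-yl acetate]
Product: 2 (2E,6E)-8-hydroxy-3,7-dimethylocta-2,6-dien-1-yl acetate
Conditions: SeO2 (0.3 equiv), t-BuOOH (3 equiv), salicylic acid (0.1 equiv), CH2Cl2, rt, 24 h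
Reagents that add atoms: tert-butyl hydroperoxide, CC(C)(C)OO
Why: Selenium dioxide allylic oxidation (ene reaction then [2,3] shift, SeO2 re-oxidised by t-BuOOH) attacks the electron-rich 6,7-alkene at its (E)-methyl group and leaves the acetate-deactivated 2,3-alkene alone, giving the (6E)-allylic alcohol; no stereocentre is formed.

Step 2
Reactants: 2 (2E,6E)-8-hydroxy-3,7-dimethylocta-2,6-dien-1-yl acetate
Product: 3 (2E,6E)-8-bromo-3,7-dimethylocta-2,6-dien-1-yl acetate
Conditions: CBr4, PPh3, CH2Cl2, 0 °C
Reagents that add atoms: carbon tetrabromide, BrC(Br)(Br)Br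
Why: Appel reaction; SN2 displacement of the alkoxyphosphonium ion by bromide at the primary carbon keeps both E alkenes and the acetate intact.

Step 3
Reactants: 4 hydroxyacetone
Product: 5 2-methylbut-3-yne-1,2-diol (racemic)
Conditions: HC≡CMgBr (2.5 equiv), THF, 0 °C → rt; aq. NH4Cl
Reagents that add atoms: ethynylmagnesium bromide, C#C[Mg]Br
Why: Grignard 1,2-addition to the ketone after the first equivalent has deprotonated the OH group; the tertiary carbinol centre is formed racemic, which does not matter because it becomes an sp2 furan carbon in step 5.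

Step 4
Reactants: 3 (2E,6E)-8-bromo-3,7-dimethylocta-2,6-dien-1-yl acetate; 5 2-methylbut-3-yne-1,2-diol
Product: 7 (2E,6E)-3,7,11-trimethyldodeca-2,6-dien-9-yne-1,11,12-triol, via enyne diol acetate 6 (not isolated)
Conditions: CuI (0.2 equiv), NaI (0.2 equiv), K2CO3 (1.5 equiv), DMF, rt, 16 h; then MeOH, rt, 3 h (same flask)
Reagents that add atoms: none
Why: Copper-catalysed alkyne–allyl halide coupling (copper acetylide, SN2 at the primary allylic carbon) gives the skipped enyne with the E alkene retained and the free OH groups tolerated, and carbonate-catalysed transesterification with methanol then removes the acetate; the carbinol centre stays racemic.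

Step 5
Reactants: 7 (2E,6E)-3,7,11-trimethyldodeca-2,6-dien-9-yne-1,11,12-triol
Product: 8 (2E,6E)-3,7-dimethyl-8-(4-methylfuran-2-yl)octa-2,6-dien-1-ol
Conditions: AgNO3 on silica (10 mol% Ag), CH2Cl2, rt, dark, 3 h
Reagents that add atoms: none
Why: Silver(I)-catalysed cycloisomerisation and dehydration of a 3-alkyne-1,2-diol: the primary OH adds 5-endo-dig to the silver-activated alkyne (C–O bond), protodemetalation and loss of the tertiary OH as water aromatise the ring, and the diol connectivity fixes the 2-alkyl-4-methyl pattern; the remote allylic alcohol and the alkenes are spectators.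

Step 6
Reactants: 9 4,7-dihydroxycoumarin (4,7-dihydroxy-2H-chromen-2-one)
Product: 11 7-[(tert-butyldimethylsilyl)oxy]-4-hydroxy-2H-chromen-2-one, via bis-silyl coumarin 10 (not isolated)
Conditions: TBSCl (2.3 equiv), imidazole, DMF, rt; then THF/H2O/AcOH, rt
Reagents that add atoms: tert-butyldimethylsilyl chloride, CC(C)(C)[Si](C)(C)Cl
Why: Silyl protection of both OH groups followed by selective hydrolysis: the 4-O-silyl group is a vinylogous silyl ester and falls off in mild aqueous acid, while the aryl silyl ether stays.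

Step 7
Reactants: 8 (2E,6E)-3,7-dimethyl-8-(4-methylfuran-2-yl)octa-2,6-dien-1-ol; 11 7-[(tert-butyldimethylsilyl)oxy]-4-hydroxy-2H-chromen-2-one
Product: 12 7-[(tert-butyldimethylsilyl)oxy]-4-{[(2E,6E)-3,7-dimethyl-8-(4-methylfuran-2-yl)octa-2,6-dien-1-yl]oxy}-2H-chromen-2-one
Conditions: PPh3 (1.3 equiv), DIAD (1.3 equiv), THF, 0 °C → rt
Reagents that add atoms: none
Why: Mitsunobu etherification: the vinylogous acid 11 (pKa about 4) protonates the betaine and its O4 attacks the alkoxyphosphonium ion of the primary allylic alcohol by SN2, forming the C4–O–C1′ bond with both E alkenes, the furan and the silyl ether untouched; no stereocentre is formed.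

Step 8
Reactants: 12 7-[(tert-butyldimethylsilyl)oxy]-4-{[(2E,6E)-3,7-dimethyl-8-(4-methylfuran-2-yl)octa-2,6-dien-1-yl]oxy}-2H-chromen-2-one
Product: 13 7-[(tert-butyldimethylsilyl)oxy]-4-hydroxy-3-[(3S,6E)-3,7-dimethyl-8-(4-methylfuran-2-yl)octa-1,6-dien-3-yl]-2H-chromen-2-one
Conditions: G·BArF4 (20 mol%, whichever enantiomer gives the drawn configuration; G = N,N′-bis[trans-2-(2-phenylpyrrol-1-yl)cyclohexyl]guanidinium), hexanes/toluene 4:1, 45 °C, 5 d
Reagents that add atoms: none
Why: Proposed new method: the C2-symmetric guanidinium ion gives two N–H···O hydrogen bonds to the lactone O–C=O unit of 12 and so stabilises the negative charge that builds there in the dipolar chair-like [3,3] transition state (O4–C1′ breaking, C3–C3′ forming), which should let the shift run at 45 °C where the thermal reaction (above about 110 °C) is silent; one 2-arylpyrrole arm lies over one face of the pyranone and holds the electron-poor allyl fragment there by a cation–π contact, so only one of the two mirror-image chairs is favoured and, with the appropriate catalyst enantiomer, C3 bonds to the Si face of C3′ of the (2′E)-allyl unit, setting the quaternary centre as (S) in 13 (the same spatial arrangement as (R) in 16); because no free allyl cation forms, the branched [3,3] product and not the linear [1,3] product is expected; the closest known reaction type is the hydrogen-bond-donor (guanidinium) catalysed enantioselective Claisen rearrangement of O-allyl β-keto esters and ester-substituted allyl vinyl ethers, which has not been shown for 4-allyloxycoumarins or for a γ,γ-dialkyl allyl terminus giving an all-carbon quaternary centre.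

Step 9
Reactants: 13 7-[(tert-butyldimethylsilyl)oxy]-4-hydroxy-3-[(3S,6E)-3,7-dimethyl-8-(4-methylfuran-2-yl)octa-1,6-dien-3-yl]-2H-chromen-2-one
Product: 16 (3R,6E)-1-(2,4-dihydroxyphenyl)-3-ethenyl-3,7-dimethyl-8-(4-methylfuran-2-yl)oct-6-en-1-one, via desilylated coumarin 14 (not isolated), via beta-keto acid 15 (not isolated)
Conditions: 2 M NaOH, EtOH/H2O 1:1, 85 °C, Ar, 16 h; then 1 M HCl to pH 4, rt → 40 °C
Reagents that add atoms: none
Why: Classical ketonic cleavage of a 3-substituted 4-hydroxycoumarin: hydroxide removes the aryl silyl ether and opens the lactone, and the β-keto acid loses CO2 on acidification, so C3 becomes the ketone CH2 and O1 the ortho-OH; the quaternary centre has no acidic hydrogen and cannot epimerise, the C2 centre of 15 (epimers) disappears with the CO2, and furan and alkenes are stable to aqueous base.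

**Compound list**
1 | geranyl acetate, (2E)-3,7-dimethylocta-2,6-dien-1-yl acetate | CC(=O)OC/C=C(\C)CCC=C(C)C | starting material
2 | (2E,6E)-8-hydroxy-3,7-dimethylocta-2,6-dien-1-yl acetate | CC(=O)OC/C=C(\C)CC/C=C(\C)CO | intermediate
3 | (2E,6E)-8-bromo-3,7-dimethylocta-2,6-dien-1-yl acetate | CC(=O)OC/C=C(\C)CC/C=C(\C)CBr | intermediate
4 | hydroxyacetone | CC(=O)CO | starting material
5 | 2-methylbut-3-yne-1,2-diol (racemic) | C#CC(C)(O)CO | intermediate
6 | (2E,6E)-11,12-dihydroxy-3,7,11-trimethyldodeca-2,6-dien-9-yn-1-yl acetate (racemic at C11) | CC(=O)OC/C=C(\C)CC/C=C(\C)CC#CC(C)(O)CO | intermediate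
7 | (2E,6E)-3,7,11-trimethyldodeca-2,6-dien-9-yne-1,11,12-triol (racemic at C11) | OC/C=C(\C)CC/C=C(\C)CC#CC(C)(O)CO | intermediate
8 | (2E,6E)-3,7-dimethyl-8-(4-methylfuran-2-yl)octa-2,6-dien-1-ol | OC/C=C(\C)CC/C=C(\C)Cc1cc(C)co1 | intermediate
9 | 4,7-dihydroxycoumarin (4,7-dihydroxy-2H-chromen-2-one) | O=C1C=C(O)c2ccc(O)cc2O1 | starting material
10 | 4,7-bis[(tert-butyldimethylsilyl)oxy]-2H-chromen-2-one | O=C1C=C(O[Si](C)(C)C(C)(C)C)c2ccc(O[Si](C)(C)C(C)(C)C)cc2O1 | intermediate
11 | 7-[(tert-butyldimethylsilyl)oxy]-4-hydroxy-2H-chromen-2-one | O=C1C=C(O)c2ccc(O[Si](C)(C)C(C)(C)C)cc2O1 | intermediate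
12 | 7-[(tert-butyldimethylsilyl)oxy]-4-{[(2E,6E)-3,7-dimethyl-8-(4-methylfuran-2-yl)octa-2,6-dien-1-yl]oxy}-2H-chromen-2-one | O=C1C=C(OC/C=C(\C)CC/C=C(\C)Cc2cc(C)co2)c2ccc(O[Si](C)(C)C(C)(C)C)cc2O1 | intermediate
13 | 7-[(tert-butyldimethylsilyl)oxy]-4-hydroxy-3-[(3S,6E)-3,7-dimethyl-8-(4-methylfuran-2-yl)octa-1,6-dien-3-yl]-2H-chromen-2-one | C=C[C@](C)(CC/C=C(\C)Cc1cc(C)co1)C1=C(O)c2ccc(O[Si](C)(C)C(C)(C)C)cc2OC1=O | intermediate
14 | 4,7-dihydroxy-3-[(3S,6E)-3,7-dimethyl-8-(4-methylfuran-2-yl)octa-1,6-dien-3-yl]-2H-chromen-2-one | C=C[C@](C)(CC/C=C(\C)Cc1cc(C)co1)C1=C(O)c2ccc(O)cc2OC1=O | intermediate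
15 | (3S,6E)-2-(2,4-dihydroxybenzoyl)-3-ethenyl-3,7-dimethyl-8-(4-methylfuran-2-yl)oct-6-enoic acid (C2 epimers) | C=C[C@](C)(CC/C=C(\C)Cc1cc(C)co1)C(C(=O)O)C(=O)c1ccc(O)cc1O | intermediate
16 | (3R,6E)-1-(2,4-dihydroxyphenyl)-3-ethenyl-3,7-dimethyl-8-(4-methylfuran-2-yl)oct-6-en-1-one | C=C[C@](C)(CC/C=C(\C)Cc1cc(C)co1)CC(=O)c1ccc(O)cc1O | target

**Step count and risks**
Total steps: 9. Longest linear sequence: 7 steps (1 → 2 → 3 → 7 → 8 → 12 → 13 → 16; steps 1, 2, 4, 5, 7, 8, 9).

Most likely to fail:

- **Step 8 (proposed new step).** The catalysed shift may be too slow below the temperature of the racemic thermal reaction, the acidic product may inhibit the catalyst, or face discrimination on the flat coumarin may be poor. Fallback with known chemistry, from 12: heat in toluene at 110 °C (thermal Claisen rearrangement of a 4-allyloxycoumarin). This gives the racemate, that is 13 together with its mirror image, 7-[(tert-butyldimethylsilyl)oxy]-4-hydroxy-3-[(3R,6E)-3,7-dimethyl-8-(4-methylfuran-2-yl)octa-1,6-dien-3-yl]-2H-chromen-2-one F1. The two are separated by preparative chiral SFC (or by crystallising the quinidine salt of the acidic 4-hydroxycoumarin); the fallback returns at 13.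

- **Step 7.** The ambident coumarin anion may be alkylated at O2 or C3 as well as O4. Fallback, from 11: TsCl, Et3N, CH2Cl2 gives 7-[(tert-butyldimethylsilyl)oxy]-2-oxo-2H-chromen-4-yl 4-methylbenzenesulfonate F2. The sodium alkoxide of 8 (NaH, THF, 0 °C) then adds at C4 and expels tosylate (addition–elimination, a vinylogous acyl substitution of the kind known for 4-sulfonyloxy- and 4-halocoumarins). Here the coumarin is the electrophile, so only the O4 ether can form; the fallback returns at 12.

- **Step 4.** The acetylide may attack the γ-carbon of the allylic bromide (branched product), or the skipped enyne may isomerise under base. Fallback, from 3: commercial 3-methylfuran is borylated at its unhindered α-position ([Ir(OMe)(cod)]2, dtbpy, B2pin2) to 4,4,5,5-tetramethyl-2-(4-methylfuran-2-yl)-1,3,2-dioxaborolane F3. Suzuki–Miyaura coupling of F3 with 3 (Pd(PPh3)4, K3PO4, THF/H2O, 50 °C; linear product from the π-allyl) gives (2E,6E)-3,7-dimethyl-8-(4-methylfuran-2-yl)octa-2,6-dien-1-yl acetate F4. K2CO3/MeOH then removes the acetate; the fallback returns at 8 and bypasses steps 4 and 5.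

**Further compounds**
F1 | step 8 | 7-[(tert-butyldimethylsilyl)oxy]-4-hydroxy-3-[(3R,6E)-3,7-dimethyl-8-(4-methylfuran-2-yl)octa-1,6-dien-3-yl]-2H-chromen-2-one | C=C[C@@](C)(CC/C=C(\C)Cc1cc(C)co1)C1=C(O)c2ccc(O[Si](C)(C)C(C)(C)C)cc2OC1=O
F2 | step 7 | 7-[(tert-butyldimethylsilyl)oxy]-2-oxo-2H-chromen-4-yl 4-methylbenzenesulfonate | O=C1C=C(OS(=O)(=O)c2ccc(C)cc2)c2ccc(O[Si](C)(C)C(C)(C)C)cc2O1
F3 | step 4 | 4,4,5,5-tetramethyl-2-(4-methylfuran-2-yl)-1,3,2-dioxaborolane | Cc1coc(B2OC(C)(C)C(C)(C)O2)c1
F4 | step 4 | (2E,6E)-3,7-dimethyl-8-(4-methylfuran-2-yl)octa-2,6-dien-1-yl acetate | CC(=O)OC/C=C(\C)CC/C=C(\C)Cc1cc(C)co1
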